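**Retrosynthetic overview**

- Feature: in the ring C5–C10 the acrylic-arm carbon C7 lies para to the quaternary C10, and the vinyl carbon C1 on C10 is cis to the C5 arm (C4). The carbocycle therefore maps onto 4-methyl-4-(acryloyloxymethyl)cyclohexa-2,5-dienone, with C7 as the carbonyl carbon and the tether C1–O–C15(=O)–C4 as the future vinyl group and allyl arm.
- Key disconnection C4–C5: a desymmetrising Rauhut–Currier cyclisation closes the cis-fused α-methylene δ-lactone on the benzoic-acid-derived carbocycle (the only ring closed in the route, opened again later) and sets C5 and C10.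
- C6–OH comes from Rubottom oxidation on the convex face; the lactone is reduced to the C15 allylic alcohol and the C1 alcohol, and C1 is taken to the vinyl group by oxidation and Wittig methylenation.
- The C7 ketone becomes an enol triflate and is coupled with the C11 unit (Suzuki); C6–OH-directed epoxidation and Pd–formate hydrogenolysis with inversion at C7 then set C7 and C8.
- C8–OH is esterified with the (R)-side-chain acid made from (R)-3-hydroxy-γ-butyrolactone, C12 is oxidised to the acid, and all silyl groups are removed.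

Key step: step 5

Remark: ring carbons carry the locants C5–C10 of the target (C1/C2 vinyl, C4/C3/C15 the arm on C5, C11/C13/C12 the arm on C7), and β is the ring face of the C10 methyl. The target SMILES is read as vinyl α, C5 arm α, O6 β, C7 arm β, O8 β, side chain (3R). The valine-derived phosphine catalyst in step 5 is used as whichever enantiomer gives the required sense of induction.

**Route**

Step 1
Reactants: 1 benzoic acid; 2 iodomethane
Product: 4 1-methylcyclohexa-2,5-diene-1-carboxylic acid, via Birch dianion 3 (not isolated)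
Conditions: Li, NH3(l), THF, −78 °C; then MeI; aq. HCl work-up
Reagents that add atoms: none
Why: Birch reduction of the benzoate gives the dienediolate 3, which is C-alkylated at the ipso carbon (Birch reductive alkylation) to the 1,4-diene acid.

Step 2
Reactants: 4 1-methylcyclohexa-2,5-diene-1-carboxylic acid
Product: 5 (1-methylcyclohexa-2,5-dien-1-yl)methanol
Conditions: LiAlH4, THF, 0 °C → reflux
Reagents that add atoms: none
Why: Hydride reduction with LiAlH4 takes the hindered carboxylic acid to the neopentyl alcohol and leaves the isolated 1,4-diene untouched.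

Step 3
Reactants: 5 (1-methylcyclohexa-2,5-dien-1-yl)methanol; 6 acryloyl chloride
Product: 7 (1-methylcyclohexa-2,5-dien-1-yl)methyl acrylate
Conditions: Et3N, DMAP (cat.), CH2Cl2, 0 °C
Reagents that add atoms: none
Why: Acylation of the primary alcohol with the acid chloride and an amine base (esterification) installs the acrylate tether.

Step 4
Reactants: 7 (1-methylcyclohexa-2,5-dien-1-yl)methyl acrylate
Product: 8 (1-methyl-4-oxocyclohexa-2,5-dien-1-yl)methyl acrylate
Conditions: CrO3, 3,5-dimethylpyrazole, CH2Cl2, −20 °C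
Reagents that add atoms: chromium trioxide, O=[Cr](=O)=O
Why: Allylic oxidation with CrO3–3,5-dimethylpyrazole converts the doubly allylic CH2 of the 1,4-diene into the cross-conjugated dienone, and the electron-poor acrylate is inert.

Step 5
Reactants: 8 (1-methyl-4-oxocyclohexa-2,5-dien-1-yl)methyl acrylate
Product: 9 (4aS,8aR)-8a-methyl-4-methylidene-4a,5-dihydro-1H-isochromene-3,6(4H,8aH)-dione (cis-fused α-methylene δ-lactone enone; C10 methyl β, H5 β, lactone ring on the α face)
Conditions: 1-[3,5-bis(trifluoromethyl)phenyl]-3-[1-(diphenylphosphanyl)-3-methylbutan-2-yl]thiourea (10 mol%, enantiomer chosen for (4aS,8aR)-9), CHCl3 (0.02 M), 0 °C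
Reagents that add atoms: none
Why: Rauhut–Currier reaction: the phosphine adds to the unhindered β-carbon of the acrylate, the phosphonium enolate adds through C4 to C5 of one enone arm, and proton transfer with β-elimination of the phosphine restores the C4 methylene and frees the catalyst. The closest known reaction is the enantioselective intramolecular Rauhut–Currier desymmetrisation of acrylate-tethered cyclohexadienones by amino-acid-derived phosphines that carry a hydrogen-bond donor; the tether used here is one CH2 longer than in the γ-lactone cases. The δ-lactone ring closes by a 6-exo-trig Michael addition. The relative configuration of C5 and C10 is fixed by the three-atom tether, which can deliver C4 only to the face of the flat dienone that carries C1, so the ring fusion is cis. The absolute configuration comes from the catalyst, whose thiourea binds the dienone carbonyl and holds one of the two enantiotopic enone arms next to the phosphonium enolate. The step needs phosphine attack on the acrylate and not on the dienone, which the quaternary C10 beside both dienone β-carbons secures, and high dilution to suppress intermolecular coupling.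

Step 6
Reactants: 9 cis-fused α-methylene δ-lactone enone
Product: 10 trimethylsilyl dienol ether of 9 (C6=C7 and C8=C9 double bonds, OSiMe3 on C7)
Conditions: TMSOTf, Et3N, CH2Cl2, 0 °C
Reagents that add atoms: trimethylsilyl trifluoromethanesulfonate, C[Si](C)(C)OS(=O)(=O)C(F)(F)F
Why: Soft enolisation of the enone can only occur at C6 because the γ-carbon C10 is quaternary, so silyl dienol ether formation gives the 2-silyloxy-1,3-diene regiospecifically.

Step 7
Reactants: 10 trimethylsilyl dienol ether
Product: 12 6β-hydroxy derivative of 9 (OH trans to the C5–C4 bond), via α-silyloxy ketone 11 (not isolated)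
Conditions: mCPBA, NaHCO3, CH2Cl2, −20 °C; then aq. citric acid, THF, 0 °C
Reagents that add atoms: 3-chloroperoxybenzoic acid, OOC(=O)c1cccc(Cl)c1
Why: Rubottom oxidation: the peracid epoxidises the electron-rich C6=C7 enol ether from the convex β face opposite the cis-fused lactone ring, and silyl migration followed by acid work-up gives the 6β-alcohol, which is also the more stable equatorial epimer.

Step 8
Reactants: 12 6β-hydroxy lactone enone
Product: 13 6β-(triethylsilyloxy) lactone enone
Conditions: TESCl, imidazole, DMF, 0 °C → rt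
Reagents that add atoms: chlorotriethylsilane, CC[Si](Cl)(CC)CC
Why: Imidazole-mediated silylation of the secondary α-hydroxy ketone protects O6 for the reduction and enolate steps.

Step 9
Reactants: 13 6β-(triethylsilyloxy) lactone enone
Product: 14 triol (ring C5–C10 with 8,9-ene; 7-OH as either epimer; 6β-OSiEt3; 5α-C(=CH2)CH2OH; 10β-CH3; 10α-CH2OH)
Conditions: i-Bu2AlH (excess), CH2Cl2, −78 °C → rt; Rochelle salt work-up
Reagents that add atoms: none
Why: i-Bu2AlH reduces the α-methylene lactone to the allylic diol and the enone carbonyl by 1,2-addition (hydride reduction), which removes the acrylate acceptor before any conjugate hydride chemistry, and the C7 configuration is irrelevant because C7 is reoxidised.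

Step 10
Reactants: 14 triol
Product: 15 15-O-tert-butyldiphenylsilyl diol (as 14 with 5α-C(=CH2)CH2OSiPh2t-Bu; 7-OH and 10α-CH2OH free)
Conditions: TBDPSCl (1.05 equiv), imidazole, CH2Cl2, −20 → 0 °C
Reagents that add atoms: tert-butylchlorodiphenylsilane, CC(C)(C)[Si](Cl)(c1ccccc1)c1ccccc1
Why: Sterically controlled silyl ether formation: the bulky chlorosilane reacts at the unhindered allylic primary hydroxyl on C15 much faster than at the neopentyl primary hydroxyl on C1 or the secondary hydroxyl on C7.

Step 11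
Reactants: 15 diol
Product: 16 keto aldehyde (8,9-en-7-one; 10α-CHO; 10β-CH3; 6β-OSiEt3; 5α-C(=CH2)CH2OSiPh2t-Bu)
Conditions: Dess–Martin periodinane, NaHCO3, CH2Cl2, 0 °C → rt
Reagents that add atoms: none
Why: Dess–Martin oxidation converts the neopentyl alcohol into the non-enolisable C1 aldehyde and the C7 allylic alcohol back into the enone in one operation.

Step 12
Reactants: 16 keto aldehyde
Product: 17 vinyl enone (8,9-en-7-one; 10α-vinyl; 10β-CH3; 6β-OSiEt3; 5α-C(=CH2)CH2OSiPh2t-Bu)
Conditions: Ph3PCH3Br, KN(SiMe3)2, THF, −78 → 0 °C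
Reagents that add atoms: methyltriphenylphosphonium bromide, C[P+](c1ccccc1)(c1ccccc1)c1ccccc1.[Br-]
Why: Wittig methylenation with one equivalent of ylide at low temperature is selective for the aldehyde over the conjugated ketone flanked by the silyloxy group, and the quaternary α-carbon excludes epimerisation.

Step 13
Reactants: 17 vinyl enone
Product: 19 C7 enol triflate (7,8-ene; 7-OSO2CF3; 6β-OSiEt3; 10α-vinyl; 10β-CH3; 5α-C(=CH2)CH2OSiPh2t-Bu), via lithium enolate 18 (not isolated)
Conditions: LiBH(s-Bu)3, THF, −78 °C; then PhNTf2, −78 °C → rt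
Reagents that add atoms: N-phenylbis(trifluoromethanesulfonimide), O=S(=O)(N(c1ccccc1)S(=O)(=O)C(F)(F)F)C(F)(F)F
Why: Conjugate hydride addition to the β-unsubstituted enone generates the C7–C8 lithium enolate regiospecifically, and O-triflation fixes the double bond at C7=C8 away from the oxygenated C6 (enone reduction with enolate trapping).

Step 14
Reactants: 20 4-methoxybenzyl alcohol; 21 2,3-dibromopropene
Product: 22 2-bromoallyl 4-methoxybenzyl ether
Conditions: NaH, THF/DMF, 0 °C → rt
Reagents that add atoms: none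
Why: Williamson ether synthesis: the alkoxide displaces the allylic bromide, and the vinylic bromide is inert.

Step 15
Reactants: 22 2-bromoallyl 4-methoxybenzyl ether
Product: 23 2-[3-(4-methoxybenzyloxy)prop-1-en-2-yl]-4,4,5,5-tetramethyl-1,3,2-dioxaborolane
Conditions: B2pin2, PdCl2(PPh3)2, PPh3, KOPh, toluene, 50 °C
Reagents that add atoms: bis(pinacolato)diboron, CC1(C)OB(OC1(C)C)B1OC(C)(C)C(C)(C)O1
Why: Miyaura borylation of the alkenyl bromide under palladium catalysis with phenoxide base gives the 1,1-disubstituted alkenyl boronate.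

Step 16
Reactants: 19 C7 enol triflate; 23 alkenyl boronate
Product: 24 diene (7,8-ene; 7-C(=CH2)CH2OPMB; 6β-OSiEt3; 10α-vinyl; 10β-CH3; 5α-C(=CH2)CH2OSiPh2t-Bu)
Conditions: PdCl2(dppf), K3PO4, dioxane/H2O, 60 °C
Reagents that add atoms: none
Why: Suzuki–Miyaura coupling of the enol triflate with the alkenyl boronate forms the C7–C11 bond and gives the 1,3-diene with the C12 oxygen in place.

Step 17
Reactants: 24 diene
Product: 25 dienol (as 24 with free 6β-OH)
Conditions: HF·pyridine, pyridine, THF, 0 °C
Reagents that add atoms: none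
Why: Selective desilylation: buffered HF·pyridine cleaves the triethylsilyl ether far faster than the tert-butyldiphenylsilyl ether and frees the C6 hydroxyl as a directing group.

Step 18
Reactants: 25 dienol
Product: 26 7β,8β-epoxy alcohol (6β-OH; 7-C(=CH2)CH2OPMB on the epoxide carbon C7)
Conditions: VO(acac)2 (5 mol%), t-BuOOH, CH2Cl2, 0 °C → rt
Reagents that add atoms: tert-butyl hydroperoxide, CC(C)(C)OO
Why: Hydroxyl-directed epoxidation with VO(acac)2 is specific for the allylic C7=C8 double bond and delivers oxygen syn to the 6β-hydroxyl, so the epoxide is 7β,8β and C8 is set.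

Step 19
Reactants: 26 7β,8β-epoxy alcohol
Product: 27 6β-(triethylsilyloxy) 7β,8β-epoxide
Conditions: TESCl, imidazole, DMAP (cat.), DMF, rt
Reagents that add atoms: chlorotriethylsilane, CC[Si](Cl)(CC)CC
Why: Silylation under neutral imidazole conditions leaves the acid-sensitive vinyl epoxide intact and masks O6 for the acylation and oxidation steps.

Step 20
Reactants: 27 6β-(triethylsilyloxy) 7β,8β-epoxide
Product: 28 8β-alcohol (7β-C(=CH2)CH2OPMB, 7α-H; 6β-OSiEt3; 10α-vinyl; 10β-CH3; 5α-C(=CH2)CH2OSiPh2t-Bu)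
Conditions: Pd2(dba)3·CHCl3 (cat.), PBu3, HCO2H, Et3N, dioxane, rt
Reagents that add atoms: none
Why: Palladium-catalysed formate hydrogenolysis of an alkenyl oxirane (Tsuji-type allylic hydrogenolysis): zerovalent palladium ionises the allylic C7–O bond anti to oxygen and hydride is delivered from palladium to C7 on the α face, so C7 is inverted (arm β, cis to both oxygens), the 8β-hydroxyl is kept and the olefin stays at C11=C13.

Step 21
Reactants: 29 (R)-3-hydroxy-γ-butyrolactone
Product: 31 (4R)-3-[(dimethylamino)methyl]-4-hydroxyoxolan-2-one (3,4-trans), via alkoxide enolate dianion 30 (not isolated)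
Conditions: LiN(i-Pr)2 (2.2 equiv), THF, −78 °C; then CH2=NMe2+ I−, −78 → 0 °C
Reagents that add atoms: Eschenmoser's salt (N,N-dimethylmethyleneiminium iodide), C=[N+](C)C.[I-]
Why: The alkoxide enolate dianion of the β-hydroxy lactone (Fráter–Seebach-type dianion, which cannot β-eliminate) is aminomethylated anti to the oxygen in a Mannich reaction.

Step 22
Reactants: 31 Mannich base; 2 iodomethane
Product: 33 (4R)-4-hydroxy-3-methylideneoxolan-2-one, via ammonium iodide 32 (not isolated)
Conditions: MeI, MeOH, rt; then aq. NaHCO3, CH2Cl2, rt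
Reagents that add atoms: none
Why: Quaternisation of the amine and base-induced elimination of trimethylamine (Hofmann-type elimination of a Mannich base) give the α-methylene lactone without touching the carbinol stereocentre.

Step 23
Reactants: 33 (4R)-4-hydroxy-3-methylideneoxolan-2-one
Product: 36 (3R)-3,4-bis(tert-butyldimethylsilyloxy)-2-methylidenebutanoic acid, via lithium carboxylate 34 (not isolated), via tris-silyl ester 35 (not isolated)
Conditions: LiOH, THF/H2O, 0 °C; evaporation; TBSCl, imidazole, DMF, rt; then K2CO3, MeOH/THF/H2O, 0 °C, acidify to pH 4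
Reagents that add atoms: lithium hydroxide, [Li+].[OH-]; tert-butylchlorodimethylsilane, CC(C)(C)[Si](C)(C)Cl
Why: Saponification opens the lactone to the carboxylate, exhaustive silylation caps both hydroxyls and the carboxylate, and mild carbonate hydrolysis cleaves only the labile silyl ester.

Step 24
Reactants: 28 8β-alcohol; 36 (3R)-3,4-bis(tert-butyldimethylsilyloxy)-2-methylidenebutanoic acid
Product: 37 C8 ester (8β-O-acyl with the bis-silylated (3R) side chain; 7β-C(=CH2)CH2OPMB; 6β-OSiEt3; 5α-C(=CH2)CH2OSiPh2t-Bu)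
Conditions: 2-methyl-6-nitrobenzoic anhydride, DMAP, Et3N, CH2Cl2, rt
Reagents that add atoms: none
Why: Shiina esterification: the mixed anhydride is attacked by DMAP at the aliphatic acyl group and acylates the only free hydroxyl, the equatorial C8–OH, with retention.

Step 25
Reactants: 37 C8 ester
Product: 38 C12 alcohol (as 37 with 7β-C(=CH2)CH2OH)
Conditions: DDQ, CH2Cl2/pH 7 buffer, 0 °C
Reagents that add atoms: none
Why: Oxidative cleavage of the 4-methoxybenzyl ether by DDQ proceeds through a benzylic oxocarbenium ion that water hydrolyses, and silyl ethers, esters and isolated olefins are untouched.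

Step 26
Reactants: 38 C12 alcohol
Product: 40 C12 acid (7β-C(=CH2)CO2H; all silyl ethers in place), via C12 enal 39 (not isolated)
Conditions: Dess–Martin periodinane, NaHCO3, CH2Cl2, 0 °C; then NaClO2, NaH2PO4, 2-methyl-2-butene, t-BuOH/H2O, 0 °C
Reagents that add atoms: sodium chlorite, [Na+].[O-]Cl=O
Why: Dess–Martin oxidation of the primary allylic alcohol followed in the same flask by Pinnick oxidation gives the α-substituted acrylic acid, with the chlorine scavenger protecting the olefins and the buffered medium avoiding migration of the C11=C13 bond.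

Step 27
Reactants: 40 C12 acid
Product: 41 CNP0348657.6 (target)
Conditions: HF·pyridine, pyridine, THF, 0 °C → rt
Reagents that add atoms: none
Why: Global desilylation with buffered, mildly acidic HF·pyridine removes all four silyl groups and avoids the base-induced acyl migration or lactonisation that the freed hydroxyls could undergo.

**Compound list**

1 | benzoic acid | OC(=O)c1ccccc1 | starting material
2 | iodomethane | CI | starting material
3 | dilithium (cyclohexa-2,5-dien-1-ylidene)methanediolate (Birch dianion) | [Li+].[Li+].[O-]C([O-])=C1C=CCC=C1 | intermediate (not isolated)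
4 | 1-methylcyclohexa-2,5-diene-1-carboxylic acid | CC1(C(=O)O)C=CCC=C1 | intermediate
5 | (1-methylcyclohexa-2,5-dien-1-yl)methanol | CC1(CO)C=CCC=C1 | intermediate
6 | acryloyl chloride | C=CC(=O)Cl | starting material
7 | (1-methylcyclohexa-2,5-dien-1-yl)methyl acrylate | C=CC(=O)OCC1(C)C=CCC=C1 | intermediate
8 | (1-methyl-4-oxocyclohexa-2,5-dien-1-yl)methyl acrylate | C=CC(=O)OCC1(C)C=CC(=O)C=C1 | intermediate (key-step precursor)
9 | (4aS,8aR)-8a-methyl-4-methylidene-4a,5-dihydro-1H-isochromene-3,6(4H,8aH)-dione | O=C1C=C[C@@]2(C)COC(=O)C(=C)[C@H]2C1 | intermediate (key-step product)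
10 | trimethylsilyl dienol ether of 9 (C6=C7, C8=C9; 7-OSiMe3) | O1C[C@]2(C)C=CC(O[Si](C)(C)C)=C[C@@H]2C(=C)C1=O | intermediate
11 | 6β-(trimethylsilyloxy) derivative of 9 | O1C[C@]2(C)C=CC(=O)[C@@H](O[Si](C)(C)C)[C@@H]2C(=C)C1=O | intermediate (not isolated)
12 | 6β-hydroxy derivative of 9 | O1C[C@]2(C)C=CC(=O)[C@@H](O)[C@@H]2C(=C)C1=O | intermediate
13 | 6β-(triethylsilyloxy) derivative of 9 | O1C[C@]2(C)C=CC(=O)[C@@H](O[Si](CC)(CC)CC)[C@@H]2C(=C)C1=O | intermediate
14 | triol: 5α-(3-hydroxyprop-1-en-2-yl)-10α-(hydroxymethyl)-10β-methyl-6β-(triethylsilyloxy)cyclohex-8-en-7-ol (C7 epimers) | OC[C@]1(C)C=CC(O)[C@@H](O[Si](CC)(CC)CC)[C@@H]1C(=C)CO | intermediate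
15 | 15-O-TBDPS diol: as 14 with 5α-[3-(tert-butyldiphenylsilyloxy)prop-1-en-2-yl] | OC[C@]1(C)C=CC(O)[C@@H](O[Si](CC)(CC)CC)[C@@H]1C(=C)CO[Si](c1ccccc1)(c1ccccc1)C(C)(C)C | intermediate
16 | keto aldehyde: 10α-formyl-10β-methyl-6β-(triethylsilyloxy)-5α-[3-(tert-butyldiphenylsilyloxy)prop-1-en-2-yl]cyclohex-8-en-7-one | O=C[C@]1(C)C=CC(=O)[C@@H](O[Si](CC)(CC)CC)[C@@H]1C(=C)CO[Si](c1ccccc1)(c1ccccc1)C(C)(C)C | intermediate
17 | vinyl enone: as 16 with 10α-vinyl | C=C[C@]1(C)C=CC(=O)[C@@H](O[Si](CC)(CC)CC)[C@@H]1C(=C)CO[Si](c1ccccc1)(c1ccccc1)C(C)(C)C | intermediate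
18 | lithium C7–C8 enolate of the 8,9-dihydro ketone | C=C[C@]1(C)CC=C(O[Li])[C@@H](O[Si](CC)(CC)CC)[C@@H]1C(=C)CO[Si](c1ccccc1)(c1ccccc1)C(C)(C)C | intermediate (not isolated)
19 | C7 enol triflate: 5α-[3-(tert-butyldiphenylsilyloxy)prop-1-en-2-yl]-10β-methyl-6β-(triethylsilyloxy)-10α-vinylcyclohex-7-en-7-yl trifluoromethanesulfonate | C=C[C@]1(C)CC=C(OS(=O)(=O)C(F)(F)F)[C@@H](O[Si](CC)(CC)CC)[C@@H]1C(=C)CO[Si](c1ccccc1)(c1ccccc1)C(C)(C)C | intermediate
20 | 4-methoxybenzyl alcohol | COc1ccc(CO)cc1 | starting material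
21 | 2,3-dibromopropene | C=C(Br)CBr | starting material
22 | 2-bromoallyl 4-methoxybenzyl ether | C=C(Br)COCc1ccc(OC)cc1 | intermediate
23 | 2-[3-(4-methoxybenzyloxy)prop-1-en-2-yl]-4,4,5,5-tetramethyl-1,3,2-dioxaborolane | C=C(COCc1ccc(OC)cc1)B1OC(C)(C)C(C)(C)O1 | intermediate
24 | diene: as 19 with 7-[3-(4-methoxybenzyloxy)prop-1-en-2-yl] in place of the triflate | C=C[C@]1(C)CC=C(C(=C)COCc2ccc(OC)cc2)[C@@H](O[Si](CC)(CC)CC)[C@@H]1C(=C)CO[Si](c1ccccc1)(c1ccccc1)C(C)(C)C | intermediate
25 | dienol: as 24 with free 6β-OH | C=C[C@]1(C)CC=C(C(=C)COCc2ccc(OC)cc2)[C@@H](O)[C@@H]1C(=C)CO[Si](c1ccccc1)(c1ccccc1)C(C)(C)C | intermediate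
26 | 7β,8β-epoxy 6β-alcohol | C=C[C@]1(C)C[C@H]2O[C@@]2(C(=C)COCc3ccc(OC)cc3)[C@@H](O)[C@@H]1C(=C)CO[Si](c1ccccc1)(c1ccccc1)C(C)(C)C | intermediate
27 | 7β,8β-epoxide with 6β-OSiEt3 | C=C[C@]1(C)C[C@H]2O[C@@]2(C(=C)COCc3ccc(OC)cc3)[C@@H](O[Si](CC)(CC)CC)[C@@H]1C(=C)CO[Si](c1ccccc1)(c1ccccc1)C(C)(C)C | intermediate
28 | 8β-alcohol: 7β-[3-(4-methoxybenzyloxy)prop-1-en-2-yl]-6β-(triethylsilyloxy)-5α-[3-(tert-butyldiphenylsilyloxy)prop-1-en-2-yl]-10β-methyl-10α-vinylcyclohexan-8β-ol | C=C[C@]1(C)C[C@@H](O)[C@@H](C(=C)COCc2ccc(OC)cc2)[C@@H](O[Si](CC)(CC)CC)[C@@H]1C(=C)CO[Si](c1ccccc1)(c1ccccc1)C(C)(C)C | intermediate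
29 | (R)-3-hydroxy-γ-butyrolactone [(4R)-4-hydroxyoxolan-2-one] | O=C1C[C@@H](O)CO1 | starting material
30 | dilithium alkoxide enolate of 29 | [Li+].[Li+].[O-]C1=C[C@@H]([O-])CO1 | intermediate (not isolated)
31 | (4R)-3-[(dimethylamino)methyl]-4-hydroxyoxolan-2-one (3,4-trans) | O=C1[C@H](CN(C)C)[C@@H](O)CO1 | intermediate
32 | trimethylammonium iodide of 31 | O=C1[C@H](C[N+](C)(C)C)[C@@H](O)CO1.[I-] | intermediate (not isolated)
33 | (4R)-4-hydroxy-3-methylideneoxolan-2-one | O=C1C(=C)[C@@H](O)CO1 | intermediate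
34 | lithium (3R)-3,4-dihydroxy-2-methylidenebutanoate | [Li+].[O-]C(=O)C(=C)[C@@H](O)CO | intermediate (not isolated)
35 | tert-butyldimethylsilyl (3R)-3,4-bis(tert-butyldimethylsilyloxy)-2-methylidenebutanoate | C=C(C(=O)O[Si](C)(C)C(C)(C)C)[C@@H](O[Si](C)(C)C(C)(C)C)CO[Si](C)(C)C(C)(C)C | intermediate (not isolated)
36 | (3R)-3,4-bis(tert-butyldimethylsilyloxy)-2-methylidenebutanoic acid | C=C(C(=O)O)[C@@H](O[Si](C)(C)C(C)(C)C)CO[Si](C)(C)C(C)(C)C | intermediate
37 | C8 ester: 28 acylated at O8 with 36 | C=C[C@]1(C)C[C@@H](OC(=O)C(=C)[C@@H](O[Si](C)(C)C(C)(C)C)CO[Si](C)(C)C(C)(C)C)[C@@H](C(=C)COCc2ccc(OC)cc2)[C@@H](O[Si](CC)(CC)CC)[C@@H]1C(=C)CO[Si](c1ccccc1)(c1ccccc1)C(C)(C)C | intermediate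
38 | C12 alcohol: as 37 with 7β-(3-hydroxyprop-1-en-2-yl) | C=C[C@]1(C)C[C@@H](OC(=O)C(=C)[C@@H](O[Si](C)(C)C(C)(C)C)CO[Si](C)(C)C(C)(C)C)[C@@H](C(=C)CO)[C@@H](O[Si](CC)(CC)CC)[C@@H]1C(=C)CO[Si](c1ccccc1)(c1ccccc1)C(C)(C)C | intermediate
39 | C12 enal: as 37 with 7β-(3-oxoprop-1-en-2-yl) | C=C[C@]1(C)C[C@@H](OC(=O)C(=C)[C@@H](O[Si](C)(C)C(C)(C)C)CO[Si](C)(C)C(C)(C)C)[C@@H](C(=C)C=O)[C@@H](O[Si](CC)(CC)CC)[C@@H]1C(=C)CO[Si](c1ccccc1)(c1ccccc1)C(C)(C)C | intermediate (not isolated)
40 | C12 acid: as 37 with 7β-(1-carboxyvinyl) | C=C[C@]1(C)C[C@@H](OC(=O)C(=C)[C@@H](O[Si](C)(C)C(C)(C)C)CO[Si](C)(C)C(C)(C)C)[C@@H](C(=C)C(=O)O)[C@@H](O[Si](CC)(CC)CC)[C@@H]1C(=C)CO[Si](c1ccccc1)(c1ccccc1)C(C)(C)C | intermediate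
41 | CNP0348657.6 | C=C[C@]1(C)C[C@@H](OC(=O)C(=C)[C@@H](O)CO)[C@@H](C(=C)C(=O)O)[C@@H](O)[C@@H]1C(=C)CO | target

**Step count**

Total step count: 27. Longest linear sequence: 22 steps (steps 1–13, 16–20 and 24–27).

**Steps most likely to fail**

1. Step 5. The six-membered closure may be slower than intermolecular Rauhut–Currier coupling of the acrylate, and the catalyst may distinguish the two enantiotopic enone arms poorly. The fallback sets out from alcohol 5 and comes back at 9; it keeps the C4–C5 bond formation but uses a stabilised carbanion. Alcohol 5 is esterified with diethylphosphonoacetic acid (DCC, DMAP) to (1-methylcyclohexa-2,5-dien-1-yl)methyl 2-(diethoxyphosphoryl)acetate F1. Oxidation with CrO3 and 3,5-dimethylpyrazole gives (1-methyl-4-oxocyclohexa-2,5-dien-1-yl)methyl 2-(diethoxyphosphoryl)acetate F2. A desymmetrising intramolecular Michael addition of the phosphonoacetate carbanion under a cinchona-derived quaternary ammonium phase-transfer catalyst with Cs2CO3 closes the cis-fused lactone to the α-(diethoxyphosphoryl) δ-lactone enone F3. Horner–Wadsworth–Emmons reaction with aqueous formaldehyde and K2CO3 installs the methylene and delivers 9.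

2. Step 20. Hydride may be transferred to the primary terminus C13 of the allyl complex, giving the tetrasubstituted C7=C11 olefin. The complex may also lose its facial memory by η3–η1–η3 isomerisation through C13, or collapse by β-hydride elimination to dienes. The fallback sets out from epoxide 27 and comes back at 28. Epoxide 27 is opened in 1,4-fashion by N-isopropylidene-N′-(2-nitrobenzenesulfonyl)hydrazine under Pd(PPh3)4 catalysis to the allylic sulfonyl hydrazone with 8β-hydroxyl and C7=C11 double bond F4. Hydrolysis in trifluoroethanol–water frees the monoalkyl diazene. Its retro-ene loss of N2 can place hydrogen only on C7 and moves the double bond to C11=C13; the hydrogen is expected to arrive anti to the two flanking β-oxygens, which gives 28.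

3. Step 13. The borohydride may attack the carbonyl (1,2-reduction) because C9 sits next to the quaternary C10, or the hindered enolate may be triflated slowly. The fallback sets out from enone 17 and comes back at 19 through enolate 18. Enone 17 undergoes catalytic 1,4-hydrosilylation with [(Ph3P)CuH]6 and PhMe2SiH to the isolable dimethyl(phenyl)silyl enol ether of the 8,9-dihydro ketone F5. MeLi in THF cleaves the Si–O bond to regenerate lithium enolate 18, which is triflated with PhNTf2 as in step 13 to give 19.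

Further compounds
F1 | step 5 | (1-methylcyclohexa-2,5-dien-1-yl)methyl 2-(diethoxyphosphoryl)acetate | CCOP(=O)(OCC)CC(=O)OCC1(C)C=CCC=C1
F2 | step 5 | (1-methyl-4-oxocyclohexa-2,5-dien-1-yl)methyl 2-(diethoxyphosphoryl)acetate | CCOP(=O)(OCC)CC(=O)OCC1(C)C=CC(=O)C=C1
F3 | step 5 | cis-fused α-(diethoxyphosphoryl) δ-lactone enone (C4 epimers; C5 and C10 as in 9) | O1C[C@]2(C)C=CC(=O)C[C@@H]2C(P(=O)(OCC)OCC)C1=O
F4 | step 20 | allylic sulfonyl hydrazone with 8β-hydroxyl and C7=C11 double bond (N-isopropylidene-N′-(2-nitrobenzenesulfonyl)hydrazino group on C13) | C=C[C@]1(C)C[C@@H](O)C(=C(COCc2ccc(OC)cc2)CN(N=C(C)C)S(=O)(=O)c2ccccc2[N+](=O)[O-])[C@@H](O[Si](CC)(CC)CC)[C@@H]1C(=C)CO[Si](c1ccccc1)(c1ccccc1)C(C)(C)C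
F5 | step 13 | dimethyl(phenyl)silyl enol ether of the 8,9-dihydro ketone (C7=C8; 7-OSiMe2Ph) | C=C[C@]1(C)CC=C(O[Si](C)(C)c2ccccc2)[C@@H](O[Si](CC)(CC)CC)[C@@H]1C(=C)CO[Si](c1ccccc1)(c1ccccc1)C(C)(C)C
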